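**Retrosynthetic overview**
1. Last bond: the C8–CH2 diarylmethane link, made by trapping the ortho-quinone methide of the acetyl-methyl-phloroglucinol half (released from its Mannich base) with (2S)-6-prenylpinocembrin.
2. Key disconnection: the O1–C2 ether bond of ring C, closed by a site- and enantioselective oxa-Michael addition of the open-chain chalcone; this sets the only stereocentre.
3. The chalcone comes from aldol condensation of C-prenylated phloroacetophenone with benzaldehyde; the prenyl group comes from prenyl bromide.
4. Ring order: ring A, ring B and the second phloroglucinol ring are bought as arenes; ring C is the only ring formed (step 3).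

Assumption: 1-(2,4,6-trihydroxy-3-methylphenyl)ethanone is taken as a catalogue compound; the other starting materials are commodity chemicals.

**Route**

Step 1
Reactants: 1 1-(2,4,6-trihydroxyphenyl)ethanone (phloroacetophenone, 2 equiv); 2 1-bromo-3-methylbut-2-ene (prenyl bromide, 1 equiv)
Product: 3 1-[2,4,6-trihydroxy-3-(3-methylbut-2-en-1-yl)phenyl]ethanone
Conditions: 10% aq. KOH, 0 °C → rt, 3 h
Reagents that add atoms: none
Why: Base-mediated C-alkylation of the ambident phloroglucinolate (phenoxide C-prenylation) at one of the two equivalent ring CH positions gives the mono-C-prenyl ketone after rearomatisation; excess 1 holds back di-prenylation and no stereocentre is formed.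

Step 2
Reactants: 3 1-[2,4,6-trihydroxy-3-(3-methylbut-2-en-1-yl)phenyl]ethanone; 4 benzaldehyde
Product: 6 (E)-3-phenyl-1-[2,4,6-trihydroxy-3-(3-methylbut-2-en-1-yl)phenyl]prop-2-en-1-one, via racemic aldol adduct 5 (not isolated)
Conditions: LiN(SiMe3)2 (6 equiv), THF, −78 °C → rt, 12 h; 1 M HCl, 0 °C
Reagents that add atoms: none
Why: Aldol condensation of Claisen–Schmidt type on the fully lithiated substrate: excess LiN(SiMe3)2 forms the trilithium phenoxide–enolate, which adds to benzaldehyde, and the aldolate eliminates (E1cB) on warming and acidic quench to the (E)-enone, so no protecting groups are needed and no stereocentre remains.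

Step 3
Reactants: 6 (E)-3-phenyl-1-[2,4,6-trihydroxy-3-(3-methylbut-2-en-1-yl)phenyl]prop-2-en-1-one
Product: 7 (2S)-5,7-dihydroxy-6-(3-methylbut-2-en-1-yl)-2-phenyl-2,3-dihydro-4H-chromen-4-one ((S)-6-prenylpinocembrin)
Conditions: 3,3'-bis(2,4,6-triisopropylphenyl)-1,1'-binaphthyl-2,2'-diyl hydrogen phosphate (TRIP, 10 mol %, its enantiomer chosen for the (2S)-flavanone), anhydrous CH2Cl2/PhCF3 (1:1), 0 °C, 48 h
Reagents that add atoms: none
Why: Proposed new method: the chiral phosphoric acid acts as a bifunctional proton shuttle (P=O takes the proton of the attacking phenol while P–OH activates the enone carbonyl, whose other lone pair stays chelated by the prenyl-buttressed 2'-OH), so the 6-endo oxa-Michael closure should go through the unhindered 6'-OH that fits between the 3,3'-aryl walls (giving the 6-prenyl and not the 8-prenyl flavanone), and the chiral pocket is expected to expose the Si face of C-β, which gives (2S); the closest known reaction types are chiral phosphoric acid-catalysed intramolecular aza-Michael cyclisation of 2'-aminochalcones and bifunctional thiourea-catalysed oxa-Michael closure of activated 2'-hydroxychalcones, neither shown for an unactivated, unprotected 2',4',6'-trihydroxychalcone with two different ortho-phenols.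

Step 4
Reactants: 8 1-(2,4,6-trihydroxy-3-methylphenyl)ethanone; 9 N,N-dimethylmethaniminium iodide (Eschenmoser's salt, 1.05 equiv)
Product: 10 1-{3-[(dimethylamino)methyl]-2,4,6-trihydroxy-5-methylphenyl}ethanone
Conditions: MeCN, 0 °C → rt, 2 h; aq. NaHCO3 to pH 7, collect the precipitate
Reagents that add atoms: none
Why: Mannich aminomethylation by a preformed iminium ion (electrophilic aromatic substitution) at the only unsubstituted carbon of the acylphloroglucinol ring, so a single regioisomer forms and no stereocentre is created.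

Step 5
Reactants: 7 (2S)-5,7-dihydroxy-6-(3-methylbut-2-en-1-yl)-2-phenyl-2,3-dihydro-4H-chromen-4-one (1.0 equiv); 10 1-{3-[(dimethylamino)methyl]-2,4,6-trihydroxy-5-methylphenyl}ethanone (1.1 equiv, added in portions)
Product: 12 (2S)-8-[(3-acetyl-2,4,6-trihydroxy-5-methylphenyl)methyl]-5,7-dihydroxy-6-(3-methylbut-2-en-1-yl)-2-phenyl-2,3-dihydro-4H-chromen-4-one (target), via ortho-quinone methide 11 (not isolated)
Conditions: AcOH (1.5 equiv), 1,4-dioxane, 70 °C, N2, 6 h
Reagents that add atoms: none
Why: Thermal loss of Me2NH from the ortho-hydroxybenzylamine gives ortho-quinone methide 11, which is trapped in a Michael-type Friedel–Crafts alkylation by C-8 of 7 (its only free aromatic carbon); the acetic acid buffer keeps the medium non-basic so that ring C does not open and C-2 stays (S).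

**Compound list**
1 | 1-(2,4,6-trihydroxyphenyl)ethanone (phloroacetophenone) | CC(=O)c1c(O)cc(O)cc1O | starting material
2 | 1-bromo-3-methylbut-2-ene (prenyl bromide) | CC(C)=CCBr | starting material
3 | 1-[2,4,6-trihydroxy-3-(3-methylbut-2-en-1-yl)phenyl]ethanone | CC(=O)c1c(O)cc(O)c(CC=C(C)C)c1O | intermediate
4 | benzaldehyde | O=Cc1ccccc1 | starting material
5 | 3-hydroxy-3-phenyl-1-[2,4,6-trihydroxy-3-(3-methylbut-2-en-1-yl)phenyl]propan-1-one (racemic aldol adduct, not isolated) | CC(C)=CCc1c(O)cc(O)c(C(=O)CC(O)c2ccccc2)c1O | intermediate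
6 | (E)-3-phenyl-1-[2,4,6-trihydroxy-3-(3-methylbut-2-en-1-yl)phenyl]prop-2-en-1-one | CC(C)=CCc1c(O)cc(O)c(C(=O)/C=C/c2ccccc2)c1O | intermediate
7 | (2S)-5,7-dihydroxy-6-(3-methylbut-2-en-1-yl)-2-phenyl-2,3-dihydro-4H-chromen-4-one | CC(C)=CCc1c(O)cc2O[C@H](c3ccccc3)CC(=O)c2c1O | intermediate
8 | 1-(2,4,6-trihydroxy-3-methylphenyl)ethanone | CC(=O)c1c(O)cc(O)c(C)c1O | starting material
9 | N,N-dimethylmethaniminium iodide (Eschenmoser's salt) | C=[N+](C)C.[I-] | starting material
10 | 1-{3-[(dimethylamino)methyl]-2,4,6-trihydroxy-5-methylphenyl}ethanone | CC(=O)c1c(O)c(C)c(O)c(CN(C)C)c1O | intermediate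
11 | 4-acetyl-3,5-dihydroxy-2-methyl-6-methylidenecyclohexa-2,4-dien-1-one (ortho-quinone methide, not isolated) | CC(=O)C1=C(O)C(=C)C(=O)C(C)=C1O | intermediate
12 | (2S)-8-[(3-acetyl-2,4,6-trihydroxy-5-methylphenyl)methyl]-5,7-dihydroxy-6-(3-methylbut-2-en-1-yl)-2-phenyl-2,3-dihydro-4H-chromen-4-one | CC(=O)c1c(O)c(C)c(O)c(Cc2c(O)c(CC=C(C)C)c(O)c3c2O[C@H](c2ccccc2)CC3=O)c1O | target

**Step count**
Total steps: 5. Longest linear sequence: 4 (steps 1, 2, 3, 5); step 4 is a one-step side branch.

**Three steps most likely to fail**

Step 3 (the proposed new cyclisation). The site selectivity between the two ortho-phenols and the level and sense of induction are unproven; the enantiomer of the acid that gives 7 is the one used. Fallback with known chemistry, setting out from 6 and coming back at 7: 6 is heated with NaOAc in EtOH (ordinary chalcone–flavanone isomerisation). This gives racemic 5,7-dihydroxy-6-(3-methylbut-2-en-1-yl)-2-phenyl-2,3-dihydro-4H-chromen-4-one F3 together with its regioisomer, racemic 5,7-dihydroxy-8-(3-methylbut-2-en-1-yl)-2-phenyl-2,3-dihydro-4H-chromen-4-one F4, which is removed by chromatography. F3 is resolved by preparative HPLC on an amylose tris(3,5-dimethylphenylcarbamate) phase to give 7. The unwanted (2R)-5,7-dihydroxy-6-(3-methylbut-2-en-1-yl)-2-phenyl-2,3-dihydro-4H-chromen-4-one F5 is re-equilibrated through the chalcone under the same NaOAc conditions and recycled.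

Step 2 (condensation without protecting groups). The tetra-anion may react sluggishly, and the free 2',6'-dihydroxychalcone can partly close to racemic flavanone on work-up; this must be removed before step 3. Fallback, setting out from 3 and coming back at 6: 3 is fully protected (NaH, chloromethyl methyl ether, DMF) to 1-[2,4,6-tris(methoxymethoxy)-3-(3-methylbut-2-en-1-yl)phenyl]ethanone F1. A standard Claisen–Schmidt condensation with 4 (KOH, EtOH/H2O, rt) gives (E)-3-phenyl-1-[2,4,6-tris(methoxymethoxy)-3-(3-methylbut-2-en-1-yl)phenyl]prop-2-en-1-one F2. Brief HCl/MeOH at rt removes the three acetals to give 6.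

Step 5 (methylene bridging on the chiral flavanone). Risks are partial racemisation at C-2 by the liberated amine, and side reactions of quinone methide 11 with the prenyl alkene or with itself. Fallback, setting out from 7 and coming back at 12, with the roles of the partners reversed: 7 is aminomethylated at its only free position with 9 (MeCN, rt) to give (2S)-8-[(dimethylamino)methyl]-5,7-dihydroxy-6-(3-methylbut-2-en-1-yl)-2-phenyl-2,3-dihydro-4H-chromen-4-one F6. F6 is warmed (dioxane, 50–60 °C) with 3 equiv of 8. The acidic acylphloroglucinol protonates the amine, traps the flavanone-derived quinone methide at its single free carbon and buffers the medium, and its excess suppresses self-condensation, giving 12.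

**Further compounds**
F1 | step 2 | 1-[2,4,6-tris(methoxymethoxy)-3-(3-methylbut-2-en-1-yl)phenyl]ethanone | CC(=O)c1c(OCOC)cc(OCOC)c(CC=C(C)C)c1OCOC
F2 | step 2 | (E)-3-phenyl-1-[2,4,6-tris(methoxymethoxy)-3-(3-methylbut-2-en-1-yl)phenyl]prop-2-en-1-one | COCOc1cc(OCOC)c(C(=O)/C=C/c2ccccc2)c(OCOC)c1CC=C(C)C
F3 | step 3 | racemic 5,7-dihydroxy-6-(3-methylbut-2-en-1-yl)-2-phenyl-2,3-dihydro-4H-chromen-4-one | CC(C)=CCc1c(O)cc2OC(c3ccccc3)CC(=O)c2c1O
F4 | step 3 | racemic 5,7-dihydroxy-8-(3-methylbut-2-en-1-yl)-2-phenyl-2,3-dihydro-4H-chromen-4-one | CC(C)=CCc1c(O)cc(O)c2C(=O)CC(c3ccccc3)Oc12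
F5 | step 3 | (2R)-5,7-dihydroxy-6-(3-methylbut-2-en-1-yl)-2-phenyl-2,3-dihydro-4H-chromen-4-one | CC(C)=CCc1c(O)cc2O[C@@H](c3ccccc3)CC(=O)c2c1O
F6 | step 5 | (2S)-8-[(dimethylamino)methyl]-5,7-dihydroxy-6-(3-methylbut-2-en-1-yl)-2-phenyl-2,3-dihydro-4H-chromen-4-one | CC(C)=CCc1c(O)c(CN(C)C)c2O[C@H](c3ccccc3)CC(=O)c2c1O
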